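## The problem

1. The target is a monocyclic C25 alcohol built on a 14-membered carbocycle, numbered here C1–C14. C1 carries the chain C16(=C17H2)–C18–C19–C20=C21(C22)(C23); C4=C5 is E with methyl C24 on C4; C8=C9 is Z with methyl C25 on C8; C12 carries the hydroxymethyl carbon C15.
2. There is no ring fusion and no heteroatom in the ring, so the macrocycle must be closed at a C–C bond of a flexible chain that offers no template.
3. The two trisubstituted ring alkenes have opposite geometry in a 1,5-relationship. Neither can be left to thermodynamic control in a 14-membered ring, so both must come in from stereodefined building blocks.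
4. The stereocentres C1 (S) and C12 (S) are 1,4-related across C13–C14 and are locally mirror images of each other (ring arm C2 or C11, exocyclic carbon C16 or C15, bridge). They are too remote for one to control the other, so each needs reagent control.
5. Five alkenes rule out late ozonolysis, unselective hydrogenation or hydroboration, and strong acid. The 1,1-disubstituted C16=C17 next to the tertiary allylic C1–H could also migrate into conjugation and destroy C1.
6. The feature the plan exploits: C12 bears the exocyclic one-carbon unit C15. At the carboxyl level C15 is an acyl group outside the ring with C12 as its α-carbon, so the ring bond C12–C13 can be made by enolate alkylation while an auxiliary on C15 controls C12.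
7. The same pattern recurs at C1: C2–C1–C16(=C17)–C18…C23 is the skeleton of deconjugated geranic acid, so C1 is the α-carbon of a geranic acid dienolate.

## Retrosynthesis

**31 back to 29 (no C–C bond cut).** The C15 alcohol of 31 is the reduced form of an exocyclic acyl group, and a phenylsulfonyl group on C2 is accepted as a traceless activator. This leads to sulfone alcohol 30 and the macrocyclic imide 29. The forward steps must remove the auxiliary and the sulfone reductively without touching five alkenes.

**29 back to 27 (cut C12–C13, the ring closure).** Cutting at C2–C3 instead would close the ring by a classical sulfone alkylation but set no stereocentre. Cutting C11–C12 would need the same auxiliary but a less accessible electrophile. C12–C13 is chosen because the C13–C14 arm comes free with the C1 alkylation and the auxiliary on C15 stays outside the ring. The precursor 27 (triflate of alcohol 26) is open-chain and lacks the C12 centre. The forward reaction must be an intramolecular, auxiliary-controlled enolate alkylation at high dilution.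

**26 back to 21 and 24 (cut C9–C10).** An sp2–sp3 coupling lets the vinyl iodide 21 carry the Z geometry of C8=C9. The alkylborane from butenoyl imide 24 brings C10, C11, C12, C15 and the auxiliary in one piece. Cutting C10–C11 with a nerol-type allylic unit would need a C11 nucleophile with no handle next to C12. Hydroboration is done on 24 alone, so the C16=C17 alkene never meets the borane. The coupling must proceed with retention.

**21 back to 11 and 19 (cut C2–C3).** C3 is allylic, so it becomes the allylic bromide 19; C2 becomes the sulfonyl carbanion of 11. An organomagnesium at C2 would threaten the vinyl iodide, whereas the sulfone is inert in all later steps and leaves in the last one. The forward reaction must be SN2 without allylic transposition.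

**11 back to 4 and 5 (cut C1–C14).** Deconjugative α-alkylation of the geranic imide 4 with tert-butyl bromoacetate 5 sets C1, creates the C16=C17 methylidene and delivers the whole side chain in one step, via 7, 8, 9 and 10. The ester carbon becomes C13. The precursor is a commodity terpene acid on an auxiliary. The forward reaction needs deprotonation at the methyl group, α-attack and facial control.

**19 back to 12 and 13 (cut C7–C8, oxidise C3).** Syn-carbocupration of propyne 13 with the organocopper from bromide 12 gives the Z-vinyl iodide 17. Allylic oxidation of its E-methyl group gives 18, which is converted to 19.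

**4 and 24 back to acids and auxiliary.** Both imides come from the same oxazolidinone 2, acylated with geranic acid 1 or but-3-enoic acid 22. The locally meso relationship of C1 and C12 means both alkylations need the same enantiomer of 2.

## Roads not taken

**Alternative 1:** Cut C4=C5 by ring-closing metathesis, with C1 from the chiral pool. (4R)-Limonene A1 maps onto C13–C14–C1(C16=C17)–C2–C3–C4(C24). After prenylation of the isopropenyl methyl group and cleavage of the ring alkene it would give keto aldehyde A2, to be elaborated to triene A3. The forward key step is metathesis of A3 with the second-generation Grubbs catalyst. The chosen plan is better for these reasons: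
- A trisubstituted alkene in a 14-membered ring forms as an E/Z mixture under thermodynamic control.
- A3 holds three further alkenes that can enter metathesis.
- The ring alkene of prenylated A1 cannot be cleaved selectively beside the new side-chain alkene without protection steps.
- C12 still needs a separate auxiliary step.

**Alternative 2:** Use the local mirror symmetry of the C1/C12 pair. Each centre is the central carbon of a 2-substituted propane-1,3-diol unit, so the six-carbon core is the prochiral tetraol A4. The forward key step is a lipase-catalysed double desymmetrisation to the twofold-symmetric diacetate A5. The chosen plan is better for these reasons: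
- A lipase acetylates the same enantiotopic arm at both ends, but in 31 the ring arm and the exocyclic carbon are interchanged between the two ends.
- Both homotopic pairs of arms in A5 would therefore need statistical monofunctionalisation, then two separate couplings and a multistep build-up of C16 with its chain.
- The meso diastereomer of A5 would be hard to remove from 1,4-related acyclic centres.

**Alternative 3:** Cut C13=C14 as an alkene to be reduced later. The forward key step is ring-closing metathesis of the bis-allylic diene A6, followed by diimide reduction. The chosen plan is better for these reasons: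
- Each vinyl group of A6 lies four atoms from a trisubstituted ring alkene (C14 to C4, C13 to C9), so the ruthenium alkylidene should close a cyclopentene and expel the chain faster than it closes the 14-ring.
- The reduction would have to spare the C16=C17 alkene.
- Both stereocentres would still be set separately.

Key step: step 14

Remark: geranic acid 1 is assumed to be used as the 2E isomer; any 2Z material is removed at the stage of imide 4.
Remark: compounds 21, 26, 27, 29 and 30 are mixtures of two epimers at the sulfone-bearing carbon C2, which becomes a CH2 group in step 16.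

## Route

Step 1
Reactants: 1 (2E)-3,7-dimethylocta-2,6-dienoic acid (geranic acid); 2 (4R)-4-benzyl-1,3-oxazolidin-2-one
Product: 4 (4R)-4-benzyl-3-[(2E)-3,7-dimethylocta-2,6-dienoyl]-1,3-oxazolidin-2-one, via mixed pivalic anhydride 3 (not isolated)
Conditions: t-BuCOCl, Et3N, THF, −20 °C; then LiCl, 2, −20 °C to rt
Reagents that add atoms: none
Why: N-Acylation of the oxazolidinone through a mixed anhydride is standard for α,β-unsaturated acids and should leave the 2E double bond untouched; no stereocentre is formed.

Step 2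
Reactants: 4 (4R)-4-benzyl-3-[(2E)-3,7-dimethylocta-2,6-dienoyl]-1,3-oxazolidin-2-one; 5 tert-butyl bromoacetate
Product: 7 tert-butyl (3R)-3-{[(4R)-4-benzyl-2-oxo-1,3-oxazolidin-3-yl]carbonyl}-8-methyl-4-methylidenenon-7-enoate, via sodium dienolate 6 (not isolated)
Conditions: NaN(SiMe3)2, THF, −78 °C; then 5, −78 to −50 °C; AcOH quench at −78 °C
Reagents that add atoms: none
Why: Deconjugative α-alkylation of an N-enoyl oxazolidinone dienolate (Evans alkylation): the base should remove a proton from the C3 methyl group, which is cis to the carbonyl in the 2E imide, and the chelated Z-dienolate reacts at its α-carbon with the reactive α-bromo ester. The benzyl group shields one face, so the electrophile enters from the other and sets C1 of the target (3R in 7) while the C16=C17 methylidene is formed.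

Step 3
Reactants: 7 tert-butyl (3R)-3-{[(4R)-4-benzyl-2-oxo-1,3-oxazolidin-3-yl]carbonyl}-8-methyl-4-methylidenenon-7-enoate
Product: 8 tert-butyl (3R)-3-(hydroxymethyl)-8-methyl-4-methylidenenon-7-enoate
Conditions: LiBH4, MeOH (1 equiv), Et2O, 0 °C
Reagents that add atoms: none
Why: Reductive cleavage of an N-acyl oxazolidinone with LiBH4 is standard, spares tert-butyl esters and should not epimerise the α-centre; the auxiliary is recovered.

Step 4
Reactants: 8 tert-butyl (3R)-3-(hydroxymethyl)-8-methyl-4-methylidenenon-7-enoate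
Product: 9 tert-butyl (3R)-3-(iodomethyl)-8-methyl-4-methylidenenon-7-enoate
Conditions: I2, PPh3, imidazole, CH2Cl2, 0 °C to rt
Reagents that add atoms: iodine, II
Why: Appel-type iodination of a primary alcohol under neutral conditions; the stereocentre is not involved.

Step 5
Reactants: 9 tert-butyl (3R)-3-(iodomethyl)-8-methyl-4-methylidenenon-7-enoate
Product: 10 tert-butyl (3R)-8-methyl-4-methylidene-3-[(phenylsulfonyl)methyl]non-7-enoate
Conditions: PhSO2Na, Bu4NI (cat.), DMF, 60 °C
Reagents that add atoms: sodium benzenesulfinate, [Na+].[O-]S(=O)c1ccccc1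
Why: SN2 displacement of the primary iodide by sulfinate sulfur gives the sulfone directly and avoids a sulfide oxidation in the presence of three alkenes.

Step 6
Reactants: 10 tert-butyl (3R)-8-methyl-4-methylidene-3-[(phenylsulfonyl)methyl]non-7-enoate
Product: 11 (3R)-8-methyl-4-methylidene-3-[(phenylsulfonyl)methyl]non-7-en-1-ol
Conditions: LiAlH4, THF, 0 °C to rt
Reagents that add atoms: none
Why: LiAlH4 reduces the tert-butyl ester to the primary alcohol (C13–OH); the sulfone and the isolated alkenes are inert.

Step 7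
Reactants: 12 5-bromo-2-methylpent-2-ene; 13 propyne
Product: 17 (1Z)-1-iodo-2,6-dimethylhepta-1,5-diene, via Grignard reagent 14 (not isolated), via alkylcopper 15 (not isolated), via alkenylcopper 16 (not isolated)
Conditions: Mg, Et2O; CuBr·SMe2, Et2O/Me2S, −45 °C; 13, −25 °C; I2, −78 to 0 °C
Reagents that add atoms: iodine, II
Why: Syn-carbocupration of a terminal alkyne (Normant reaction) puts the alkyl group on the internal carbon and copper on the terminus, cis to the new alkyl group. Iodinolysis with retention gives the Z-vinyl iodide that carries the geometry of C8=C9.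

Step 8
Reactants: 17 (1Z)-1-iodo-2,6-dimethylhepta-1,5-diene
Product: 18 (2E,6Z)-7-iodo-2,6-dimethylhepta-2,6-dien-1-ol
Conditions: SeO2 (cat.), t-BuOOH, salicylic acid (cat.), CH2Cl2, rt
Reagents that add atoms: tert-butyl hydroperoxide, CC(C)(C)OO
Why: Selenium dioxide allylic oxidation (ene reaction, then 2,3-shift) of a terminal isopropylidene group hydroxylates the E-methyl group, which fixes C4=C5 as E; the electron-poor iodoalkene should react more slowly.

Step 9
Reactants: 18 (2E,6Z)-7-iodo-2,6-dimethylhepta-2,6-dien-1-ol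
Product: 19 (1Z,5E)-7-bromo-1-iodo-2,6-dimethylhepta-1,5-diene
Conditions: CBr4, PPh3, CH2Cl2, 0 °C
Reagents that add atoms: carbon tetrabromide, BrC(Br)(Br)Br
Why: Appel bromination of a primary allylic alcohol at 0 °C should proceed without allylic transposition or E/Z isomerisation.

Step 10
Reactants: 11 (3R)-8-methyl-4-methylidene-3-[(phenylsulfonyl)methyl]non-7-en-1-ol; 19 (1Z,5E)-7-bromo-1-iodo-2,6-dimethylhepta-1,5-diene
Product: 21 (3R,4RS,6E,10Z)-11-iodo-6,10-dimethyl-3-(6-methylhepta-1,5-dien-2-yl)-4-(phenylsulfonyl)undeca-6,10-dien-1-ol, via dilithium dianion 20 (not isolated)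
Conditions: LiN(iPr)2 (2.1 equiv), THF/DMPU, −78 °C; then 19, −78 to −40 °C
Reagents that add atoms: none
Why: C-Alkylation of the O,C-dianion of a hydroxy sulfone with a primary allylic bromide (sulfone alkylation, SN2) forms C2–C3; the amide base does not exchange the vinyl iodide. The sulfone-bearing centre forms as a mixture, which does not matter because it is removed in step 16.

Step 11
Reactants: 22 but-3-enoic acid; 2 (4R)-4-benzyl-1,3-oxazolidin-2-one
Product: 24 (4R)-4-benzyl-3-(but-3-enoyl)-1,3-oxazolidin-2-one, via mixed pivalic anhydride 23 (not isolated)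
Conditions: t-BuCOCl, Et3N, THF, −20 °C; then LiCl, 2, −20 to 0 °C
Reagents that add atoms: none
Why: Same mixed-anhydride N-acylation as in step 1; the low temperature should keep the β,γ-double bond out of conjugation.

Step 12
Reactants: 24 (4R)-4-benzyl-3-(but-3-enoyl)-1,3-oxazolidin-2-one; 21 (3R,4RS,6E,10Z)-11-iodo-6,10-dimethyl-3-(6-methylhepta-1,5-dien-2-yl)-4-(phenylsulfonyl)undeca-6,10-dien-1-ol
Product: 26 (4R)-4-benzyl-3-[(5Z,9E,12RS,13R)-15-hydroxy-6,10-dimethyl-13-(6-methylhepta-1,5-dien-2-yl)-12-(phenylsulfonyl)pentadeca-5,9-dienoyl]-1,3-oxazolidin-2-one, via B-alkyl-9-BBN adduct 25 (not isolated)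
Conditions: 24, 9-BBN dimer, THF, 0 °C to rt; then 21, Pd(dppf)Cl2 (cat.), AsPh3, Cs2CO3, DMF/H2O, rt
Reagents that add atoms: none
Why: The terminal alkene of 24 is hydroborated before 21 is added, so the C16=C17 alkene never meets the borane. B-alkyl Suzuki–Miyaura coupling with the vinyl iodide proceeds with retention and fixes C8=C9 as Z while forming C9–C10.

Step 13
Reactants: 26 (4R)-4-benzyl-3-[(5Z,9E,12RS,13R)-15-hydroxy-6,10-dimethyl-13-(6-methylhepta-1,5-dien-2-yl)-12-(phenylsulfonyl)pentadeca-5,9-dienoyl]-1,3-oxazolidin-2-one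
Product: 27 (4R)-4-benzyl-3-[(5Z,9E,12RS,13R)-6,10-dimethyl-13-(6-methylhepta-1,5-dien-2-yl)-12-(phenylsulfonyl)-15-{[(trifluoromethyl)sulfonyl]oxy}pentadeca-5,9-dienoyl]-1,3-oxazolidin-2-one
Conditions: Tf2O, 2,6-lutidine, CH2Cl2, −78 °C; cold work-up, used at once
Reagents that add atoms: trifluoromethanesulfonic anhydride, O=S(=O)(OS(=O)(=O)C(F)(F)F)C(F)(F)F
Why: Triflation of the only hydroxyl group at low temperature; imide, sulfone and alkenes are inert to these conditions.

Step 14
Reactants: 27 (4R)-4-benzyl-3-[(5Z,9E,12RS,13R)-6,10-dimethyl-13-(6-methylhepta-1,5-dien-2-yl)-12-(phenylsulfonyl)-15-{[(trifluoromethyl)sulfonyl]oxy}pentadeca-5,9-dienoyl]-1,3-oxazolidin-2-one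
Product: 29 (4R)-4-benzyl-3-{[(1S,4Z,8E,11RS,12R)-5,9-dimethyl-12-(6-methylhepta-1,5-dien-2-yl)-11-(phenylsulfonyl)cyclotetradeca-4,8-dien-1-yl]carbonyl}-1,3-oxazolidin-2-one, via sodium enolate 28 (not isolated)
Conditions: slow addition of 27 to NaN(SiMe3)2 (1.2 equiv), THF, −78 to −45 °C, final concentration about 0.002 M
Reagents that add atoms: none
Why: Proposed new method: the base deprotonates the imide α-carbon C12 (far more acidic than the tertiary C–H next to the sulfone) to the chelated sodium Z-enolate 28, whose carbon displaces the primary triflate at C13 by SN2; the closest known reaction type is the intermolecular alkylation of oxazolidinone-imide sodium enolates with primary alkyl triflates (Evans alkylation), and macrocyclisation by intramolecular alkylation of stabilised carbanions is well known for 14-membered terpenoid rings. The 14-membered ring closes in a 14-exo-tet mode with the enolate double bond and the auxiliary outside the ring, so the chain only has to deliver C13 to C12. The new stereocentre C12 is controlled by the auxiliary alone: in the chelated Z-enolate the benzyl group shields one face and C13 adds to the other, which gives the required (S) configuration with the same enantiomer of the auxiliary and the same facial sense as in step 2. The remote centre C1 and the epimeric sulfone carbon should not influence this choice. The step needs C- over O-alkylation, cyclisation over oligomerisation and substitution over elimination; the chelated sodium enolate, the pseudo-high dilution from slow addition and an unhindered primary triflate at low temperature should secure these. Reaction of the hindered amide base with the triflate should be slower than enolisation.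

Step 15
Reactants: 29 (4R)-4-benzyl-3-{[(1S,4Z,8E,11RS,12R)-5,9-dimethyl-12-(6-methylhepta-1,5-dien-2-yl)-11-(phenylsulfonyl)cyclotetradeca-4,8-dien-1-yl]carbonyl}-1,3-oxazolidin-2-one
Product: 30 [(1S,4Z,8E,11RS,12R)-5,9-dimethyl-12-(6-methylhepta-1,5-dien-2-yl)-11-(phenylsulfonyl)cyclotetradeca-4,8-dien-1-yl]methanol
Conditions: LiBH4, MeOH (1 equiv), Et2O/THF, 0 °C
Reagents that add atoms: none
Why: Reductive removal of the auxiliary as in step 3 turns the exocyclic acyl carbon into the C15 hydroxymethyl group without touching C12, the sulfone or the alkenes.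

Step 16
Reactants: 30 [(1S,4Z,8E,11RS,12R)-5,9-dimethyl-12-(6-methylhepta-1,5-dien-2-yl)-11-(phenylsulfonyl)cyclotetradeca-4,8-dien-1-yl]methanol
Product: 31 [(1S,4Z,8E,12S)-5,9-dimethyl-12-(6-methylhepta-1,5-dien-2-yl)cyclotetradeca-4,8-dien-1-yl]methanol (target)
Conditions: Na/Hg (6% Na), Na2HPO4, MeOH/THF, −20 to 0 °C
Reagents that add atoms: none
Why: Reductive desulfonylation of an alkyl phenyl sulfone with sodium amalgam in buffered methanol (two electron transfers, then protonation) turns C2 into CH2 and removes the epimeric centre; isolated di- and trisubstituted alkenes are not reduced under these conditions.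

## Compound list

1 | (2E)-3,7-dimethylocta-2,6-dienoic acid (geranic acid) | CC(C)=CCC/C(C)=C/C(=O)O | starting material
2 | (4R)-4-benzyl-1,3-oxazolidin-2-one | O=C1N[C@H](Cc2ccccc2)CO1 | starting material
3 | (2E)-3,7-dimethylocta-2,6-dienoic pivalic anhydride | CC(C)=CCC/C(C)=C/C(=O)OC(=O)C(C)(C)C | intermediate
4 | (4R)-4-benzyl-3-[(2E)-3,7-dimethylocta-2,6-dienoyl]-1,3-oxazolidin-2-one | CC(C)=CCC/C(C)=C/C(=O)N1[C@H](Cc2ccccc2)COC1=O | intermediate
5 | tert-butyl bromoacetate | CC(C)(C)OC(=O)CBr | starting material
6 | sodium (1Z)-1-[(4R)-4-benzyl-2-oxo-1,3-oxazolidin-3-yl]-7-methyl-3-methylideneocta-1,6-dien-1-olate | [Na+].[O-]/C(=C\C(=C)CCC=C(C)C)N1[C@H](Cc2ccccc2)COC1=O | intermediate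
7 | tert-butyl (3R)-3-{[(4R)-4-benzyl-2-oxo-1,3-oxazolidin-3-yl]carbonyl}-8-methyl-4-methylidenenon-7-enoate | C=C(CCC=C(C)C)[C@@H](CC(=O)OC(C)(C)C)C(=O)N1[C@H](Cc2ccccc2)COC1=O | intermediate
8 | tert-butyl (3R)-3-(hydroxymethyl)-8-methyl-4-methylidenenon-7-enoate | C=C(CCC=C(C)C)[C@@H](CC(=O)OC(C)(C)C)CO | intermediate
9 | tert-butyl (3R)-3-(iodomethyl)-8-methyl-4-methylidenenon-7-enoate | C=C(CCC=C(C)C)[C@@H](CC(=O)OC(C)(C)C)CI | intermediate
10 | tert-butyl (3R)-8-methyl-4-methylidene-3-[(phenylsulfonyl)methyl]non-7-enoate | C=C(CCC=C(C)C)[C@@H](CC(=O)OC(C)(C)C)CS(=O)(=O)c1ccccc1 | intermediate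
11 | (3R)-8-methyl-4-methylidene-3-[(phenylsulfonyl)methyl]non-7-en-1-ol | C=C(CCC=C(C)C)[C@@H](CCO)CS(=O)(=O)c1ccccc1 | intermediate
12 | 5-bromo-2-methylpent-2-ene | CC(C)=CCCBr | starting material
13 | propyne | CC#C | starting material
14 | (4-methylpent-3-en-1-yl)magnesium bromide | CC(C)=CCC[Mg]Br | intermediate
15 | (4-methylpent-3-en-1-yl)copper | CC(C)=CCC[Cu] | intermediate
16 | [(1Z)-2,6-dimethylhepta-1,5-dien-1-yl]copper | CC(C)=CCC/C(C)=C\[Cu] | intermediate
17 | (1Z)-1-iodo-2,6-dimethylhepta-1,5-diene | CC(C)=CCC/C(C)=C\I | intermediate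
18 | (2E,6Z)-7-iodo-2,6-dimethylhepta-2,6-dien-1-ol | OC/C(C)=C/CC/C(C)=C\I | intermediate
19 | (1Z,5E)-7-bromo-1-iodo-2,6-dimethylhepta-1,5-diene | BrC/C(C)=C/CC/C(C)=C\I | intermediate
20 | dilithium dianion of 11 (lithium alkoxide and α-sulfonyl carbanion) | [Li+].[Li+].C=C(CCC=C(C)C)[C@@H](CC[O-])[CH-]S(=O)(=O)c1ccccc1 | intermediate
21 | (3R,4RS,6E,10Z)-11-iodo-6,10-dimethyl-3-(6-methylhepta-1,5-dien-2-yl)-4-(phenylsulfonyl)undeca-6,10-dien-1-ol | C=C(CCC=C(C)C)[C@@H](CCO)C(C/C(C)=C/CC/C(C)=C\I)S(=O)(=O)c1ccccc1 | intermediate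
22 | but-3-enoic acid | C=CCC(=O)O | starting material
23 | but-3-enoic pivalic anhydride | C=CCC(=O)OC(=O)C(C)(C)C | intermediate
24 | (4R)-4-benzyl-3-(but-3-enoyl)-1,3-oxazolidin-2-one | C=CCC(=O)N1[C@H](Cc2ccccc2)COC1=O | intermediate
25 | (4R)-4-benzyl-3-[4-(9-borabicyclo[3.3.1]nonan-9-yl)butanoyl]-1,3-oxazolidin-2-one | O=C(CCCB1C2CCCC1CCC2)N1[C@H](Cc2ccccc2)COC1=O | intermediate
26 | (4R)-4-benzyl-3-[(5Z,9E,12RS,13R)-15-hydroxy-6,10-dimethyl-13-(6-methylhepta-1,5-dien-2-yl)-12-(phenylsulfonyl)pentadeca-5,9-dienoyl]-1,3-oxazolidin-2-one | C=C(CCC=C(C)C)[C@@H](CCO)C(C/C(C)=C/CC/C(C)=C\CCCC(=O)N1[C@H](Cc2ccccc2)COC1=O)S(=O)(=O)c1ccccc1 | intermediate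
27 | (4R)-4-benzyl-3-[(5Z,9E,12RS,13R)-6,10-dimethyl-13-(6-methylhepta-1,5-dien-2-yl)-12-(phenylsulfonyl)-15-{[(trifluoromethyl)sulfonyl]oxy}pentadeca-5,9-dienoyl]-1,3-oxazolidin-2-one | C=C(CCC=C(C)C)[C@@H](CCOS(=O)(=O)C(F)(F)F)C(C/C(C)=C/CC/C(C)=C\CCCC(=O)N1[C@H](Cc2ccccc2)COC1=O)S(=O)(=O)c1ccccc1 | intermediate
28 | sodium Z-enolate of 27 (enolate carbon C12, O–Na on C15) | [Na+].C=C(CCC=C(C)C)[C@@H](CCOS(=O)(=O)C(F)(F)F)C(C/C(C)=C/CC/C(C)=C\CC/C=C(\[O-])N1[C@H](Cc2ccccc2)COC1=O)S(=O)(=O)c1ccccc1 | intermediate
29 | (4R)-4-benzyl-3-{[(1S,4Z,8E,11RS,12R)-5,9-dimethyl-12-(6-methylhepta-1,5-dien-2-yl)-11-(phenylsulfonyl)cyclotetradeca-4,8-dien-1-yl]carbonyl}-1,3-oxazolidin-2-one | C=C(CCC=C(C)C)[C@@H]1C(S(=O)(=O)c2ccccc2)C/C(C)=C/CC/C(C)=C\CC[C@H](C(=O)N2[C@H](Cc3ccccc3)COC2=O)CC1 | intermediate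
30 | [(1S,4Z,8E,11RS,12R)-5,9-dimethyl-12-(6-methylhepta-1,5-dien-2-yl)-11-(phenylsulfonyl)cyclotetradeca-4,8-dien-1-yl]methanol | C=C(CCC=C(C)C)[C@@H]1C(S(=O)(=O)c2ccccc2)C/C(C)=C/CC/C(C)=C\CC[C@H](CO)CC1 | intermediate
31 | [(1S,4Z,8E,12S)-5,9-dimethyl-12-(6-methylhepta-1,5-dien-2-yl)cyclotetradeca-4,8-dien-1-yl]methanol | C=C(CCC=C(C)C)[C@@H]1CC/C(C)=C/CC/C(C)=C\CC[C@H](CO)CC1 | target

## Step count and least certain steps

Total steps: 16. Longest linear sequence: 12 steps (steps 1–6, 10, 12–16).

**Step 14 (key step, Proposed new method).** What may go wrong: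
- intermolecular alkylation leading to oligomers;
- O-alkylation of the enolate by the hard triflate;
- loss of the triflate by elimination or hydrolysis before ring closure;
- breakdown of the sodium enolate if the temperature must be raised;
- erosion of facial selectivity if the ring-forming transition state strains the chelate.

Fallback (known reaction types only; sets out from 11, 18 and 25, returns at 30). The ring is closed at C2–C3 by sulfone alkylation, and C12 is set beforehand by an intermolecular imide alkylation. Alcohol 11 is converted with Tf2O and 2,6-lutidine into sulfone triflate F1. Alcohol 18 is silylated (t-BuMe2SiCl, imidazole) to vinyl iodide silyl ether F2, which is coupled with borane 25 under the conditions of step 12 to chain imide F3. The sodium enolate of F3 (NaN(SiMe3)2, THF, −78 °C) is alkylated with F1 to alkylated imide F4, which sets C12 as in step 14. LiBH4 gives primary alcohol F5, and t-BuPh2SiCl with imidazole gives bis-silyl ether F6. Ph3PBr2 in CH2Cl2 at 0 °C converts the allylic tert-butyldimethylsilyl ether directly into allylic bromide F7. Slow addition of F7 to LiN(iPr)2 in THF at −78 °C under high dilution closes the ring by alkylation of the sulfonyl carbanion to macrocyclic silyl ether F8. Bu4NF then gives 30.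

**Step 2.** What may go wrong:
- deprotonation at the C4 methylene instead of the C3 methyl group;
- γ- instead of α-alkylation;
- base-induced migration of the new methylidene double bond into conjugation, with loss of the α-configuration.

Fallback (sets out from 1 and 5, returns at 8). The stereocentre is obtained by enzymatic resolution instead of an auxiliary. Acid 1 is esterified (MeI, K2CO3, DMF) to methyl geranate F9. Its lithium dienolate (LiN(iPr)2, THF/DMPU, −78 °C) is alkylated with 5 at the α-carbon to racemic diester F10. LiBH4 in THF reduces only the methyl ester and gives racemic hydroxy ester F11. A lipase (vinyl acetate, hexane), screened so that the (3S)-alcohol is acetylated, leaves the (3R)-alcohol 8 and forms (3S)-acetate F12, which is separated.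

**Step 12.** What may go wrong:
- cleavage of the imide by the aqueous base;
- protodeboronation or slow transmetalation of the imide-bearing borane.

Fallback (sets out from 2 and 21, returns at 26). The C9–C10 bond is made by an anhydrous Negishi coupling. Oxazolidinone 2 is N-acylated (n-BuLi, then 4-bromobutanoyl chloride, THF, −78 °C) to bromo imide F13. NaI in acetone gives iodo imide F14. Zinc insertion (Zn dust, LiCl, THF) gives alkylzinc iodide F15. An excess of F15 is coupled with vinyl iodide 21 (Pd(PPh3)4, THF, rt) with retention of the Z geometry to give 26.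

## Further compounds

F1 | step 14 | (3R)-8-methyl-4-methylidene-3-[(phenylsulfonyl)methyl]non-7-en-1-yl trifluoromethanesulfonate | C=C(CCC=C(C)C)[C@@H](CCOS(=O)(=O)C(F)(F)F)CS(=O)(=O)c1ccccc1
F2 | step 14 | tert-butyl{[(2E,6Z)-7-iodo-2,6-dimethylhepta-2,6-dien-1-yl]oxy}dimethylsilane | CC(C)(C)[Si](C)(C)OC/C(C)=C/CC/C(C)=C\I
F3 | step 14 | (4R)-4-benzyl-3-[(5Z,9E)-11-{[tert-butyl(dimethyl)silyl]oxy}-6,10-dimethylundeca-5,9-dienoyl]-1,3-oxazolidin-2-one | CC(C)(C)[Si](C)(C)OC/C(C)=C/CC/C(C)=C\CCCC(=O)N1[C@H](Cc2ccccc2)COC1=O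
F4 | step 14 | (4R)-4-benzyl-3-[(2S,5Z,9E)-11-{[tert-butyl(dimethyl)silyl]oxy}-6,10-dimethyl-2-{(3R)-8-methyl-4-methylidene-3-[(phenylsulfonyl)methyl]non-7-en-1-yl}undeca-5,9-dienoyl]-1,3-oxazolidin-2-one | C=C(CCC=C(C)C)[C@@H](CC[C@@H](C(=O)N1[C@H](Cc2ccccc2)COC1=O)CC/C=C(/C)CC/C=C(\C)CO[Si](C)(C)C(C)(C)C)CS(=O)(=O)c1ccccc1
F5 | step 14 | (2S,5Z,9E)-11-{[tert-butyl(dimethyl)silyl]oxy}-6,10-dimethyl-2-{(3R)-8-methyl-4-methylidene-3-[(phenylsulfonyl)methyl]non-7-en-1-yl}undeca-5,9-dien-1-ol | C=C(CCC=C(C)C)[C@@H](CC[C@@H](CO)CC/C=C(/C)CC/C=C(\C)CO[Si](C)(C)C(C)(C)C)CS(=O)(=O)c1ccccc1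
F6 | step 14 | tert-butyl{[(2S,5Z,9E)-11-{[tert-butyl(dimethyl)silyl]oxy}-6,10-dimethyl-2-{(3R)-8-methyl-4-methylidene-3-[(phenylsulfonyl)methyl]non-7-en-1-yl}undeca-5,9-dien-1-yl]oxy}diphenylsilane | C=C(CCC=C(C)C)[C@@H](CC[C@@H](CO[Si](c1ccccc1)(c1ccccc1)C(C)(C)C)CC/C=C(/C)CC/C=C(\C)CO[Si](C)(C)C(C)(C)C)CS(=O)(=O)c1ccccc1
F7 | step 14 | {[(2S,5Z,9E)-11-bromo-6,10-dimethyl-2-{(3R)-8-methyl-4-methylidene-3-[(phenylsulfonyl)methyl]non-7-en-1-yl}undeca-5,9-dien-1-yl]oxy}(tert-butyl)diphenylsilane | C=C(CCC=C(C)C)[C@@H](CC[C@@H](CO[Si](c1ccccc1)(c1ccccc1)C(C)(C)C)CC/C=C(/C)CC/C=C(\C)CBr)CS(=O)(=O)c1ccccc1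
F8 | step 14 | tert-butyl{[(1S,4Z,8E,11RS,12R)-5,9-dimethyl-12-(6-methylhepta-1,5-dien-2-yl)-11-(phenylsulfonyl)cyclotetradeca-4,8-dien-1-yl]methoxy}diphenylsilane | C=C(CCC=C(C)C)[C@@H]1C(S(=O)(=O)c2ccccc2)C/C(C)=C/CC/C(C)=C\CC[C@H](CO[Si](c2ccccc2)(c2ccccc2)C(C)(C)C)CC1
F9 | step 2 | methyl (2E)-3,7-dimethylocta-2,6-dienoate | CC(C)=CCC/C(C)=C/C(=O)OC
F10 | step 2 | 4-tert-butyl 1-methyl 2-(6-methylhepta-1,5-dien-2-yl)butanedioate (racemic) | C=C(CCC=C(C)C)C(CC(=O)OC(C)(C)C)C(=O)OC
F11 | step 2 | tert-butyl 3-(hydroxymethyl)-8-methyl-4-methylidenenon-7-enoate (racemic) | C=C(CCC=C(C)C)C(CC(=O)OC(C)(C)C)CO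
F12 | step 2 | tert-butyl (3S)-3-(acetoxymethyl)-8-methyl-4-methylidenenon-7-enoate | C=C(CCC=C(C)C)[C@H](CC(=O)OC(C)(C)C)COC(C)=O
F13 | step 12 | (4R)-4-benzyl-3-(4-bromobutanoyl)-1,3-oxazolidin-2-one | BrCCCC(=O)N1[C@H](Cc2ccccc2)COC1=O
F14 | step 12 | (4R)-4-benzyl-3-(4-iodobutanoyl)-1,3-oxazolidin-2-one | ICCCC(=O)N1[C@H](Cc2ccccc2)COC1=O
F15 | step 12 | {4-[(4R)-4-benzyl-2-oxo-1,3-oxazolidin-3-yl]-4-oxobutyl}zinc iodide | I[Zn]CCCC(=O)N1[C@H](Cc2ccccc2)COC1=O
A1 | alternative 1 | (4R)-limonene, (4R)-1-methyl-4-(prop-1-en-2-yl)cyclohex-1-ene | CC1=CC[C@@H](CC1)C(C)=C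
A2 | alternative 1 | (3R)-3-(6-methylhepta-1,5-dien-2-yl)-6-oxoheptanal | C=C(CCC=C(C)C)[C@@H](CC=O)CCC(C)=O
A3 | alternative 1 | (2S,5S)-8-methyl-5-(6-methylhepta-1,5-dien-2-yl)-2-[(3Z)-4-methylocta-3,7-dien-1-yl]non-8-en-1-ol | C=C(CCC=C(C)C)[C@@H](CC[C@@H](CO)CC/C=C(/C)CCC=C)CCC(C)=C
A4 | alternative 2 | 2,5-bis(hydroxymethyl)hexane-1,6-diol | OCC(CO)CCC(CO)CO
A5 | alternative 2 | (2R,5R)-2,5-bis(hydroxymethyl)hexane-1,6-diyl diacetate | CC(=O)OC[C@@H](CO)CC[C@H](CO)COC(C)=O
A6 | alternative 3 | (2S,5Z,9E,13R)-2-ethenyl-6,10-dimethyl-13-(6-methylhepta-1,5-dien-2-yl)pentadeca-5,9,14-trien-1-ol | C=C(CCC=C(C)C)[C@@H](C=C)CC/C(C)=C/CC/C(C)=C\CC[C@H](CO)C=C
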